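| setting | winter | spring | autumn | flask |
|---|---|---|---|---|
| left-handed substrate | 0.30 M | 0.30 M | 0.30 M | 0.30 M |
| right-handed substrate | 0.30 M | 0.30 M | 0.30 M | 0.30 M |
| partner | 0.33 M | 0.33 M | 0.49 M | 0.330 M |
| precatalyst | 24 mM | 36 mM | 48 mM | 48 mM |
| remark | run made earlier | run made earlier | run made earlier |  |
| time |  |  |  | 25 h |

| run | time / h | left-handed substrate / % | right-handed substrate / % | left-handed product / % |
|---|---|---|---|---|
| winter | 1.33 | 49 | 48 | 1 |
| winter | 2.00 | 47 | 48 | 1 |
| winter | 3.00 | 44 | 51 | 5 |
| winter | 5.00 | 41 | 44 | 11 |
| winter | 10.0 | 34 | 42 | 14 |
| winter | 15.0 | 31 | 38 | 17 |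
| spring | 1.00 | 51 | 50 | 0 |
| spring | 3.00 | 41 | 42 | 6 |
| spring | 5.00 | 39 | 44 | 9 |
| spring | 8.00 | 36 | 40 | 14 |
| spring | 12.0 | 26 | 39 | 20 |
| spring | 15.0 | 27 | 37 | 21 |
| autumn | 1.33 | 47 | 46 | 5 |
| autumn | 4.00 | 33 | 40 | 12 |
| autumn | 8.00 | 22 | 32 | 23 |
| autumn | 10.0 | 23 | 33 | 28 |
| autumn | 15.0 | 18 | 26 | 25 |

(readings scatter by 1.5 percentage points)

- free catalyst is single-handed; left-handed substrate and right-handed substrate are mirror images of each other, charged as a racemate, each of them at the stated concentration
- steps thought possible: partner + free catalyst + left-handed substrate -> free catalyst + left-handed product; partner + free catalyst + right-handed substrate -> free catalyst + right-handed product; partner + free catalyst -> spent catalyst; left-handed product <-> right-handed product; precatalyst <-> free catalyst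
- an excess is the difference of the two amounts in percent of their sum
- an excess is below zero if the other one leads

- part of the left-handed substrate and right-handed substrate charged together that has reacted at 25 h
- excess of left-handed product over right-handed product in the product at 25 h
- excess of right-handed substrate over left-handed substrate among what is left of the two at 25 h

1. I began with the easy entry in the ledger of the flask: each product molecule costs one partner, whichever hand it came from.

2. So I took as the ceiling on conversion the partner charge divided by the two substrate charges together, 55.0 %. With c(partner) at 0.330 M against 0.600 M of substrate, partner is the limiting reagent.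

3. The second entry is spent catalyst, which costs one partner per free catalyst. The precatalyst charge of 48 mM is less than c(partner), so this entry could hold 14.5 % of the partner at the outside.

4. The third entry is partner still unused. The autumn run, with this precatalyst charge but more partner, had reacted 56.0 % by 15.0 h, a reading about the size of the flask's ceiling. So I expected the flask near its ceiling but under it.

5. The forecast gave c 45 %, eP 5 % and eS 16 %, noting that “0.33 M partner caps conversion at 55% of the 0.60 M substrate”. In my ledger, its c puts 0.270 M of partner into products.

6. The flask gave c 47.3 %, eP 2.70 % and eS 18.5 %, and the forecast held within its margins.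

    partner + free catalyst + left-handed substrate → free catalyst + left-handed product (k = 0.430 /M²/min)
    partner + free catalyst + right-handed substrate → free catalyst + right-handed product (k = 0.240 /M²/min)
    partner + free catalyst → spent catalyst (k = 0.00410 /M/min)
    left-handed product ⇌ right-handed product (k = 0.00100 /min)
    precatalyst ⇌ free catalyst (K = 0.370, k = 0.00530 /min)

At 25 h, the flask's products held 0.284 M of partner. Spent catalyst in the flask held 0.00806 M of partner, hardly any of the partner charge, and 0.0380 M of partner lay unused, so conversion stood 7.7 percentage points under the ceiling of 55.0 %. The neighbouring flask with 0.12 M of precatalyst kept the same partner charge and so the same ceiling. There, spent catalyst held 0.00952 M and 0.00276 M lay unused, so 0.318 M of partner went to products, a conversion of 53.0 %.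

(All runs stem from a simulated flask with constants of no real substance.)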